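In a closed flask the incoming ligand is conserved: each exchange moves one from solution onto the complex and frees one leaving ligand.

| setting | maple | birch | autumn | dusk |
|---|---|---|---|---|
| starting complex | 20 mM | 20 mM | 20 mM | 20 mM |
| incoming ligand | 22 mM | 22 mM | 22.0 mM | 22.0 mM |
| leaving ligand | 6.1 mM | 28 mM | 20.0 mM | 5.00 mM |
| temperature | 30 °C | 41 °C |  |  |
| remark | run made earlier | run made earlier | at 25 °C until 5.0 d, from then on at 45 °C | at 25 °C throughout |
| time |  |  | 10 d | 10 d |

- maple (time / d: complex with one exchanged / %): 0.417: 34.3; 1.04: 23.1; 2.08: 16.9; 3.00: 16.0; 4.00: 16.3; 6.00: 15.1; 8.00: 15.2
- birch (time / d: complex with one exchanged / %): 0.500: 19.7; 1.04: 17.1; 1.25: 17.6; 1.67: 17.4; 2.50: 15.9; 4.00: 16.7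

(each reading ± 0.5 percentage points)

- the winner by amount of complex with one exchanged, in percent of the starting complex charged; "neither" if no more than 2 percentage points parts them (autumn / dusk / neither)
- how much complex with one exchanged is there at the end, in percent of the starting complex charged: autumn
- how much complex with one exchanged is there at the end, in percent of the starting complex charged: dusk



Autumn and dusk charge incoming ligand at 1.10 of the starting complex; this ratio is the exchange budget. It lies below two per complex, so incoming ligand is the limiting reagent for a double exchange of the whole charge. The maple run has the same budget, so its readings can open the books.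

Take the ligand as wholly bound once maple goes flat. The first entry is complex with one exchanged, read at 15.1 % of the charge, one ligand each. The first guess puts the remaining budget on a second exchange, two ligands each, which takes 47.4 % of the charge. Put back into the count of complexes, that guess leaves 37.4 % of the charge unentered. The readings of complex with one exchanged do not say what this open entry holds.

The call made here sets dusk near 15.1 % and autumn at the last birch reading, 16.7 %, or higher. How much of the open entry turns into complex with one exchanged in autumn at 45 °C cannot be read from these runs, so this call leaves the winner open.

The forecast says neither, with autumn at 16.8 % and dusk at 15 %, on the ground that “history is erased and both flasks sit at equilibrium”.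

Autumn ends at 25.6 % and dusk at 12.3 %, so the winner is autumn.

    complex with one exchanged ⇌ isomer of the product (K = 2.95, k = 0.0230 /h, Ea = 111 kJ/mol, ΔH = −65.0 kJ/mol)
    complex with one exchanged + incoming ligand → leaving ligand + complex with two exchanged (k = 4.20 /M/h, Ea = 79.0 kJ/mol)
    starting complex + incoming ligand → leaving ligand + complex with one exchanged (k = 9.77 /M/h, Ea = 48.0 kJ/mol)
    leaving ligand + starting complex → side product (k = 0.934 /M/h, Ea = 53.0 kJ/mol)
    (constants at 25 °C)

In autumn, complex with one exchanged rose from 10.9 % at 5.00 d to 25.6 % at 10.0 d, while the isomer of the product fell from 31.9 % to 14.5 %. At the end of autumn, complex with one exchanged, the isomer and twice the complex with two exchanged sum to 1.10 per starting complex, against the budget of 1.10. The neighbour charged with 55 mM of incoming ligand has a budget of 2.75, above two, and ends with 0 % of complex with one exchanged and 92.9 % of complex with two exchanged.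

The runs come from a simulation from invented constants.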